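# Proposed total synthesis of guanipiperazine A by a macrocyclising quinone methide 1,6-addition

## Analysis of the target

Guanipiperazine A (23) is a cis-2,5-dibenzylpiperazine whose two aryl groups are tied together by a diaryl ether. Piperazine C2 and C5, the two benzylic CH2 groups, the para-bridged ring B, the ether oxygen and the meta-bridged ring A form a 14-membered meta,para-cyclophane. Ring A is 1,2,3,5-tetrasubstituted: its hydroxyl is flanked by the carbon bearing guanine C8 and by the ether oxygen, and lies para to the benzylic CH2 that leads to C5. The only stereocentres are C2 and C5, both S (priorities N > CH2N > CH2Ar > H), hence cis, the pattern of two L-amino acids. Sensitive features are two basic secondary amines, an oxidisable para-alkylphenol and a polar, poorly soluble guanine with several N–H sites, which is best introduced last. The difficulty is to close the strained cyclophane while fixing C5 relative to C2. The route rests on the para relationship between the ring A hydroxyl and the ring A benzylic carbon. At the diketopiperazine oxidation level C5 is a glycine α-carbon between N4 and the C6 carbonyl, and the benzylic carbon can be the exocyclic terminus of a para-quinone methide of ring A. The C5–CH2 bond can therefore be formed by a conjugate addition that restores the aromaticity of ring A and closes the macrocycle.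

## Retrosynthetic reasoning

**23 ⇒ 22.** Only the two carbamates on N1 and N4 are removed in the last step. They keep the amines out of the aldehyde and heterocycle chemistry, and the purine, the diaryl ether and both stereocentres tolerate the acid that cleaves them.

**22 ⇒ 18 + 19.** The bonds C8–N7 and C8–N9 of the guanine are cut. C8 sits ortho to the ring A hydroxyl, so it can enter as a formyl carbon, and the pyrimidine half comes from the triaminopyrimidinone 19. The polar purine is thus absent from all earlier steps. The forward reaction must condense at the 5-amino group, close the imidazole and dehydrogenate without oxidising the phenol.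

**18 ⇒ 17 ⇒ 16 ⇒ 15 ⇒ 14.** The formyl C–C bond is cut first. The phenol of 17 has a single free ortho position, because the other is occupied by the aryloxy group and the para position by the benzylic carbon, so no regiochemical question arises. The carbamates of 17 are traced to the N4-benzyl amine 16, and the C3 and C6 methylenes of 16 to the lactam carbonyls of 15 and 14. The carbonyl oxidation level is restored because the C6 carbonyl is what makes C5 a carbon nucleophile.

**14 ⇒ 13 ⇒ 12 (key disconnection).** The C5–CH2 bond to ring A is cut. No other bond of the macrocycle combines a latent nucleophile (C5, α to the N-acyl carbamate carbonyl C6) with a latent electrophile (the para-hydroxybenzylic carbon) in this way. The cut removes the ring, one skeletal bond and the C5 stereocentre in a single step, and the forward reaction gains the aromatisation energy of ring A to pay for the strain. Forward, the quinone methide 13 must be released from the silyl-masked benzylic chloride 12 under conditions that also enolise C5 but not C2. The tether must deliver the electrophile to the face of the enolate cis to the C2 arm.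

**12 ⇒ 11 ⇒ 10 ⇒ 9 ⇒ 8.** These are adjustments of function only. The benzylic chloride comes from the alcohol 11 and this from the aldehyde 10, which serves as a robust placeholder for the benzylic leaving group through the early steps. The N1 carbamate of 10 is put on after ring formation, because N1 must first act as the nucleophile that closes the diketopiperazine. The silyl ether of 9 replaces the free phenol of 8 so that the phenoxide appears only when fluoride is added.

**8 ⇒ 7 ⇒ 6.** The lactam bond N1–C6 is cut. Forward, one acid treatment removes the N-carbamate and the acid-labile phenol ether of 6. The liberated amine of 7 closes onto the glycine ester, helped by the N-benzyl tertiary amide, which readily adopts the cis geometry.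

**6 ⇒ 5 + 2; 5 ⇒ 3 + 4; 2 ⇒ 1.** The diaryl ether is cut at the ring A carbon, so the oxygen stays with the tyrosine phenol of 5 and ring A arrives as the aryl iodide 2. The coupling is placed after the amide bond C3–N4 has been made from 3 and 4, because C2–H is then α to a tertiary amide and less prone to racemise under base than in an ester. Iodide 2 is the O-protected form of commercial 1.

## Alternatives that were turned down

**Alternative 1:** Both C–N bonds at the stereocentres (N1–C2 and N4–C5) are traced back to allylic C–O bonds.

- **Forward key step.** An achiral diaryl ether with a benzyl-protected ring A phenol and two (E)-4-arylbut-2-enyl trichloroacetimidate arms, bis-imidate A1, would undergo a double Overman rearrangement. The catalyst is the chloride-bridged cobalt-sandwich oxazoline palladacycle di-μ-chlorobis[(η5-(S)-(pR)-2-(2'-(4'-isopropyl)oxazolinyl)cyclopentadienyl-1-C,3'-N)(η4-tetraphenylcyclobutadiene)cobalt]dipalladium. The product is the (S,S)-bis(allylic trichloroacetamide) A2.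
- **For.** Two C–N bonds and both stereocentres arise in one catalytic operation from a substrate without stereochemistry. Two independent catalyst-controlled events on one molecule raise the enantiomeric purity of the (S,S) product, at the cost of a separable (R,S) diastereomer. Either enantiomer is accessible. On this point it is stronger than the chosen route, which relies on compound 3 for C2 and on substrate control for C5.
- **Against.** A2 contains neither the piperazine nor the macrocycle. Each vinyl group must still be cleaved to a one-carbon unit and joined head-to-tail to the nitrogen of the other arm, and this double closure has to build the strained 14-membered ring. The α-acylamino aldehyde termini needed for it are configurationally labile. Head-to-tail condensation of amino aldehydes passes through dihydropyrazines that aromatise easily, which would erase both stereocentres. The doubly activated homobenzylic, allylic CH2 groups of A1 are also prone to double-bond migration into conjugation with the arenes during imidate formation.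
- **Comparison.** After the diaryl ether, two chain extensions, imidate formation and the rearrangement, the sequence still needs cleavage, N-deprotection, cyclisation and reprotection before the common end game. That is clearly longer than the nine operations that bring the chosen route to the closed ring. In place of catalyst control, the chosen strategy offers a single bond formation in which macrocycle and stereocentre are created together.

**Alternative 2:** The disconnection lies inside the heterocycle: C8–N7 and C8–N9 are cut so that the imidazole ring of the guanine is grown on the arene.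

- **Forward key step.** The macrocyclic salicylaldehyde A3 (the same compound as 18) condenses with the 5-amino group of 2,5,6-triaminopyrimidin-4(3H)-one A4 (the same as 19). The 6-amino group adds to the imine carbon, and dehydrogenation gives N1,N4-di-Boc guanipiperazine A, A5 (the same as 22).
- **For.** The guanine is not carried through the synthesis, and no cross-coupling at C8 of an unprotected purine is needed. The position on ring A is dictated by the phenol. The step is a variant of a classical purine synthesis. As a single step it is more reliable than the quinone methide closure, and the chosen route uses exactly this annulation as its step 14.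
- **Against.** As the defining idea it solves only the last two bonds. The cyclophane, the cis relationship of C2 and C5 and the substitution pattern of ring A are left to an unspecified preparation of A3. The most plausible one is a copper-mediated macro-etherification of a piperazine built from two tyrosine units, which needs a separately made halogenated tyrosine unit and a hot, dilute closure.
- **Comparison.** At the end game the two strategies are equal. The chosen one adds a defined, stereochemistry-setting way to reach A3 from one tyrosine unit and one glycine unit.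

**Alternative 3:** The bond between ring A and its benzylic carbon (aryl–CH2) is cut; the benzylic carbon and C5 come from an alanine residue.

- **Forward key step.** The N-phthaloyl-alanyl-tyrosine A6, whose tyrosine oxygen carries a 2-benzyloxy-5-iodophenyl ring A, is treated with Pd(OAc)2 and AgOAc. The amide nitrogen and the carboxylate bind divalent palladium, and a methyl C–H bond of the alanine residue is cleaved to a five-membered palladacycle. Intramolecular coupling with the aryl iodide gives the 14-membered cyclophane acid A7.
- **For.** Both stereocentres come unchanged from the chiral pool, so the macrocyclisation creates no stereocentre and has no facial selectivity to control. In this respect it is stronger than the chosen step. The directing groups are native to the dipeptide, and β-arylation of N-phthaloyl alanine residues is established chemistry.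
- **Against.** The C–C bond must form by reductive elimination from a palladacycle (tetravalent palladium after oxidative addition) that is itself part of the nascent strained cyclophane. This requires about 100 °C or more and a stoichiometric silver salt. The iodide is deactivated by the para benzyloxy group, and nothing compensates the strain, so oligomerisation and loss of iodide are likely competitors. After closure the ring of A7 runs through an amide that must turn cis before the transannular lactamisation to the diketopiperazine. The phthalimide has to be removed first, and the benzyl ether on ring A costs a further deprotection before ortho-formylation.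
- **Comparison.** The chosen closure runs at room temperature without a transition metal and is driven by rearomatisation of ring A. It starts from a diketopiperazine that is already formed and delivers the ring A phenol free.

Key step: step 9

## Remarks before the steps

- Ring A is the hydroxylated ring that finally carries the guanine; ring B is the para-phenylene ring.
- The six-membered heterocycle is numbered throughout as in the target piperazine. N1 and C2 come from tyrosine (C2 bears the ring B benzyl arm) and C3 is the tyrosine carbonyl carbon. N4 and C5 come from N-benzylglycine and C6 is its carbonyl carbon.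
- Assumption: 19 is used as its commercial sulfate, and the guanine tautomer is drawn as in the target string.
- 4-Hydroxy-3-iodobenzaldehyde and N-Boc-L-tyrosine are used because the iodide couples more readily than the bromide and the free acid allows the amide to be made before the ether.

## Route

Step 1
Reactants: 1 4-hydroxy-3-iodobenzaldehyde
Product: 2 3-iodo-4-[(4-methoxybenzyl)oxy]benzaldehyde
Conditions: PMBCl, K2CO3, Bu4NI (cat.), DMF, rt
Reagents that add atoms: 4-methoxybenzyl chloride, COc1ccc(CCl)cc1
Why: Williamson etherification of an acidic (para-formyl) phenol. The 4-methoxybenzyl ether survives the basic copper coupling and is later lost in the same acid treatment that removes the N-Boc group.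

Step 2
Reactants: 3 N-(tert-butoxycarbonyl)-L-tyrosine; 4 ethyl N-benzylglycinate
Product: 5 ethyl N-benzyl-N-[N-(tert-butoxycarbonyl)-L-tyrosyl]glycinate
Conditions: EDC·HCl, HOBt, CH2Cl2, 0 °C → rt
Reagents that add atoms: none
Why: Carbodiimide/HOBt amide coupling. The urethane-protected acid does not racemise through an oxazolone, and the secondary amine outcompetes the free phenol for the active ester.

Step 3
Reactants: 5 ethyl N-benzyl-N-[N-(tert-butoxycarbonyl)-L-tyrosyl]glycinate; 2 3-iodo-4-[(4-methoxybenzyl)oxy]benzaldehyde
Product: 6 ethyl N-benzyl-N-{N-(tert-butoxycarbonyl)-O-[5-formyl-2-(4-methoxybenzyloxy)phenyl]-L-tyrosyl}glycinate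
Conditions: CuI (10 mol %), N,N-dimethylglycine hydrochloride (30 mol %), Cs2CO3, 1,4-dioxane, 90 °C
Reagents that add atoms: none
Why: Ligand-accelerated Ullmann diaryl ether synthesis between the caesium phenoxide of 5 and an aryl iodide. The phenoxide is far more reactive toward copper than the carbamate N–H, and C2–H, α to a tertiary amide and not to an ester, should resist base-induced racemisation.

Step 4
Reactants: 6 ethyl N-benzyl-N-{N-(tert-butoxycarbonyl)-O-[5-formyl-2-(4-methoxybenzyloxy)phenyl]-L-tyrosyl}glycinate
Product: 8 (2S)-4-benzyl-2-[4-(5-formyl-2-hydroxyphenoxy)benzyl]piperazine-3,6-dione, via amino ester trifluoroacetate 7 (not isolated)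
Conditions: TFA, anisole, CH2Cl2, 0 °C → rt; concentrate; then Et3N, MeOH, 50 °C
Reagents that add atoms: none
Why: Acidolysis removes the N-Boc group and the 4-methoxybenzyl ether together, with anisole trapping the benzylic cation. On neutralisation the amine of 7 lactamises onto the glycine ester, which is fast because the N-benzyl tertiary amide readily adopts the cis geometry. Any imine between the amine and the deactivated hydroxybenzaldehyde is reversible and drains into the irreversible lactam.

Step 5
Reactants: 8 (2S)-4-benzyl-2-[4-(5-formyl-2-hydroxyphenoxy)benzyl]piperazine-3,6-dione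
Product: 9 (2S)-4-benzyl-2-{4-[2-(tert-butyldimethylsilyloxy)-5-formylphenoxy]benzyl}piperazine-3,6-dione
Conditions: TBSCl, imidazole, DMF, rt
Reagents that add atoms: tert-butyldimethylsilyl chloride, CC(C)(C)[Si](C)(C)Cl
Why: Standard silylation of a phenol. The lactam N–H is not silylated lastingly, and the aryl silyl ether is the fluoride-labile mask needed for the key step.

Step 6
Reactants: 9 (2S)-4-benzyl-2-{4-[2-(tert-butyldimethylsilyloxy)-5-formylphenoxy]benzyl}piperazine-3,6-dione
Product: 10 tert-butyl (2S)-4-benzyl-2-{4-[2-(tert-butyldimethylsilyloxy)-5-formylphenoxy]benzyl}-3,6-dioxopiperazine-1-carboxylate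
Conditions: Boc2O, DMAP (0.2 equiv), MeCN, rt
Reagents that add atoms: di-tert-butyl dicarbonate, CC(C)(C)OC(=O)OC(=O)OC(C)(C)C
Why: DMAP-catalysed acylation of the only N–H (N1) gives the N-acyl carbamate. This makes the C6 carbonyl imide-like and thereby acidifies C5–H but not C2–H.

Step 7
Reactants: 10 tert-butyl (2S)-4-benzyl-2-{4-[2-(tert-butyldimethylsilyloxy)-5-formylphenoxy]benzyl}-3,6-dioxopiperazine-1-carboxylate
Product: 11 tert-butyl (2S)-4-benzyl-2-{4-[2-(tert-butyldimethylsilyloxy)-5-(hydroxymethyl)phenoxy]benzyl}-3,6-dioxopiperazine-1-carboxylate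
Conditions: NaBH4 (0.5 equiv), THF/EtOH (10:1), −40 °C; AcOH quench
Reagents that add atoms: none
Why: Chemoselective borohydride reduction. An aromatic aldehyde is reduced quickly at this temperature, whereas N-acyl carbamate and imide carbonyls react only slowly near room temperature, as in aldehyde reductions next to N-acyloxazolidinones.

Step 8
Reactants: 11 tert-butyl (2S)-4-benzyl-2-{4-[2-(tert-butyldimethylsilyloxy)-5-(hydroxymethyl)phenoxy]benzyl}-3,6-dioxopiperazine-1-carboxylate
Product: 12 tert-butyl (2S)-4-benzyl-2-{4-[2-(tert-butyldimethylsilyloxy)-5-(chloromethyl)phenoxy]benzyl}-3,6-dioxopiperazine-1-carboxylate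
Conditions: MsCl, LiCl, 2,4,6-collidine, DMF, 0 °C
Reagents that add atoms: lithium chloride, [Li+].[Cl-]
Why: Mesylation with in situ chloride exchange. The electron-rich benzylic mesylate is displaced by chloride as it forms, under buffered non-acidic conditions that spare the silyl ether and the N-acyl carbamate. 12 is used directly after a cold aqueous work-up.

Step 9
Reactants: 12 tert-butyl (2S)-4-benzyl-2-{4-[2-(tert-butyldimethylsilyloxy)-5-(chloromethyl)phenoxy]benzyl}-3,6-dioxopiperazine-1-carboxylate
Product: 14 (2S,5S)-N1-Boc-N4-benzyl macrocyclic diketopiperazine with free ring A phenol, via quinone methide 13 (not isolated)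
Conditions: CsF (5 equiv), 4 Å MS, DMF, 0 °C → rt, 12 added by syringe pump to a final 2 mM
Reagents that add atoms: none
Why: Proposed new method: fluoride cleaves the aryl silyl ether of 12, the phenoxide expels the para-benzylic chloride by 1,6-elimination to give quinone methide 13, and the caesium enolate at C5 (formed by fluoride in DMF and relayed by the phenoxide that each ring closure releases) adds through carbon to the exocyclic methylene, after which ring A is aromatic again. The closest known reaction type is the fluoride- or base-triggered generation of para-quinone methides from 4-silyloxybenzyl halides followed by 1,6-addition of stabilised carbanions such as malonates and glycine-derived enolates; new here are the singly activated diketopiperazine enolate and the macrocyclising mode. The 14-membered ring closes by a 14-endo-trig conjugate addition, and a direct enolate displacement of chloride (14-exo-tet) would converge on the same bond. The new stereocentre C5 is set by substrate control: allylic-type strain with the N1 carbamate holds the C2 benzyl arm pseudoaxial, the tethered electrophile can reach the planar enolate only from that face, and the cis (2S,5S) isomer results; because C5–H stays acidic in 14, a wrong isomer could not persist in a ring that only the cis arrangement can span. Site selectivity for C5 over C2 follows because only the C6 carbonyl belongs to the N-acyl carbamate, whereas C2–H is α to an ordinary tertiary amide and would have to become planar against the Boc group. Carbon over oxygen alkylation and ring closure over oligomerisation are secured by reversibility: adducts of 13 with fluoride, chloride, phenoxide or the enolate oxygen are para-hydroxybenzyl derivatives that re-eliminate under the conditions, whereas the C–C bond forms irreversibly, and slow addition at millimolar concentration suppresses bimolecular C-alkylation.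

Step 10
Reactants: 14 (2S,5S)-N1-Boc-N4-benzyl macrocyclic diketopiperazine with free ring A phenol
Product: 15 (2S,5S)-N4-benzyl macrocyclic diketopiperazine with N1–H and free ring A phenol
Conditions: TFA, anisole, CH2Cl2, 0 °C → rt
Reagents that add atoms: none
Why: Acidolysis of the N-acyl carbamate returns the secondary lactam. It is removed before hydride reduction because the activated C6 carbonyl would otherwise be opened.

Step 11
Reactants: 15 (2S,5S)-N4-benzyl macrocyclic diketopiperazine with N1–H and free ring A phenol
Product: 16 (2S,5S)-N4-benzyl macrocyclic piperazine with free ring A phenol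
Conditions: BH3·THF (excess), THF, reflux; then MeOH, aq HCl, reflux; aq NaOH
Reagents that add atoms: none
Why: Borane reduction of both lactam carbonyls (C3 and C6) to methylenes, the standard conversion of a diketopiperazine into a piperazine. Neither C2 nor C5 is enolised by this electrophilic reductant, so the (2S,5S) configuration is kept, and acidic methanolysis breaks the amine–borane complexes.

Step 12
Reactants: 16 (2S,5S)-N4-benzyl macrocyclic piperazine with free ring A phenol
Product: 17 (2S,5S)-N1,N4-di-Boc macrocyclic piperazine with free ring A phenol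
Conditions: H2 (1 atm), Pd(OH)2/C, Boc2O, MeOH, rt; then K2CO3, MeOH
Reagents that add atoms: di-tert-butyl dicarbonate, CC(C)(C)OC(=O)OC(=O)OC(C)(C)C
Why: Hydrogenolysis of the N4-benzyl group with in situ carbamate formation. N1–H is acylated at once and N4 as soon as it is freed, while the homobenzylic C–N bonds and the diaryl ether are inert. The carbonate treatment cleaves any aryl carbonate formed at the phenol.

Step 13
Reactants: 17 (2S,5S)-N1,N4-di-Boc macrocyclic piperazine with free ring A phenol
Product: 18 (2S,5S)-N1,N4-di-Boc macrocyclic piperazine salicylaldehyde (formyl ortho to the ring A hydroxyl)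
Conditions: MgCl2, Et3N, (CH2O)n, MeCN, reflux
Reagents that add atoms: paraformaldehyde (formaldehyde), C=O
Why: Casnati–Skattebøl ortho-formylation. Formaldehyde is delivered within the magnesium phenoxide to the ortho carbon, and the benzylic alkoxide is oxidised by a second formaldehyde. Ring A has one free ortho position only, the other being occupied by the aryloxy group and the para position by the benzylic carbon.

Step 14
Reactants: 18 (2S,5S)-N1,N4-di-Boc macrocyclic piperazine salicylaldehyde; 19 2,5,6-triaminopyrimidin-4(3H)-one sulfate
Product: 22 N1,N4-di-Boc guanipiperazine A, via Schiff base 20 (not isolated), via dihydropurine 21 (not isolated)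
Conditions: NaOAc, DMSO, N2, 80 °C; then FeCl3 (10 mol %), O2 (1 atm), 80 °C
Reagents that add atoms: none
Why: Oxidative variant of the Traube purine synthesis. The most nucleophilic 5-amino group of 19 gives Schiff base 20, the 6-amino group adds to the imine carbon to give aminal 21, and aerobic dehydrogenation aromatises the imidazole ring. Near-neutral conditions keep both Boc groups, and the phenol has no free ortho or para position to be attacked.

Step 15
Reactants: 22 N1,N4-di-Boc guanipiperazine A
Product: 23 guanipiperazine A
Conditions: TFA, H2O (5 %), CH2Cl2, 0 °C → rt; then NH3, MeOH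
Reagents that add atoms: none
Why: Acidolytic cleavage of both tert-butyl carbamates. The purine, the diaryl ether and both stereocentres are inert to acid, and neutralisation releases the free base.

## Compound list

1 | 4-hydroxy-3-iodobenzaldehyde | O=Cc1ccc(O)c(I)c1 | starting material
2 | 3-iodo-4-[(4-methoxybenzyl)oxy]benzaldehyde | O=Cc1ccc(OCc2ccc(OC)cc2)c(I)c1 | intermediate
3 | N-(tert-butoxycarbonyl)-L-tyrosine | CC(C)(C)OC(=O)N[C@@H](Cc1ccc(O)cc1)C(=O)O | starting material
4 | ethyl N-benzylglycinate | CCOC(=O)CNCc1ccccc1 | starting material
5 | ethyl N-benzyl-N-[N-(tert-butoxycarbonyl)-L-tyrosyl]glycinate | CCOC(=O)CN(Cc1ccccc1)C(=O)[C@H](Cc1ccc(O)cc1)NC(=O)OC(C)(C)C | intermediate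
6 | ethyl N-benzyl-N-{N-(tert-butoxycarbonyl)-O-[5-formyl-2-(4-methoxybenzyloxy)phenyl]-L-tyrosyl}glycinate | CCOC(=O)CN(Cc1ccccc1)C(=O)[C@H](Cc1ccc(Oc2cc(C=O)ccc2OCc2ccc(OC)cc2)cc1)NC(=O)OC(C)(C)C | intermediate
7 | ethyl N-benzyl-N-[O-(5-formyl-2-hydroxyphenyl)-L-tyrosyl]glycinate (formed as trifluoroacetate, not isolated) | CCOC(=O)CN(Cc1ccccc1)C(=O)[C@@H](N)Cc1ccc(Oc2cc(C=O)ccc2O)cc1 | intermediate
8 | (2S)-4-benzyl-2-[4-(5-formyl-2-hydroxyphenoxy)benzyl]piperazine-3,6-dione | O=C1CN(Cc2ccccc2)C(=O)[C@H](Cc2ccc(Oc3cc(C=O)ccc3O)cc2)N1 | intermediate
9 | (2S)-4-benzyl-2-{4-[2-(tert-butyldimethylsilyloxy)-5-formylphenoxy]benzyl}piperazine-3,6-dione | O=C1CN(Cc2ccccc2)C(=O)[C@H](Cc2ccc(Oc3cc(C=O)ccc3O[Si](C)(C)C(C)(C)C)cc2)N1 | intermediate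
10 | tert-butyl (2S)-4-benzyl-2-{4-[2-(tert-butyldimethylsilyloxy)-5-formylphenoxy]benzyl}-3,6-dioxopiperazine-1-carboxylate | O=C1CN(Cc2ccccc2)C(=O)[C@H](Cc2ccc(Oc3cc(C=O)ccc3O[Si](C)(C)C(C)(C)C)cc2)N1C(=O)OC(C)(C)C | intermediate
11 | tert-butyl (2S)-4-benzyl-2-{4-[2-(tert-butyldimethylsilyloxy)-5-(hydroxymethyl)phenoxy]benzyl}-3,6-dioxopiperazine-1-carboxylate | O=C1CN(Cc2ccccc2)C(=O)[C@H](Cc2ccc(Oc3cc(CO)ccc3O[Si](C)(C)C(C)(C)C)cc2)N1C(=O)OC(C)(C)C | intermediate
12 | tert-butyl (2S)-4-benzyl-2-{4-[2-(tert-butyldimethylsilyloxy)-5-(chloromethyl)phenoxy]benzyl}-3,6-dioxopiperazine-1-carboxylate | ClCc1ccc(O[Si](C)(C)C(C)(C)C)c(Oc2ccc(C[C@H]3C(=O)N(Cc4ccccc4)CC(=O)N3C(=O)OC(C)(C)C)cc2)c1 | intermediate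
13 | tert-butyl (2S)-4-benzyl-2-{4-[(3-methylidene-6-oxocyclohexa-1,4-dien-1-yl)oxy]benzyl}-3,6-dioxopiperazine-1-carboxylate (quinone methide, not isolated) | C=C1C=CC(=O)C(Oc2ccc(C[C@H]3C(=O)N(Cc4ccccc4)CC(=O)N3C(=O)OC(C)(C)C)cc2)=C1 | intermediate
14 | (2S,5S)-N1-Boc-N4-benzyl macrocyclic diketopiperazine (C2 and C5 benzylic arms joined through ring B–O–ring A, ring A hydroxyl free) | c1cc2cc(c1O)Oc1ccc(cc1)C[C@H]1C(=O)N(Cc3ccccc3)[C@H](C(=O)N1C(=O)OC(C)(C)C)C2 | intermediate
15 | (2S,5S)-N4-benzyl macrocyclic diketopiperazine (N1–H, ring A hydroxyl free) | c1cc2cc(c1O)Oc1ccc(cc1)C[C@H]1C(=O)N(Cc3ccccc3)[C@H](C(=O)N1)C2 | intermediate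
16 | (2S,5S)-N4-benzyl macrocyclic piperazine (N1–H, ring A hydroxyl free) | c1cc2cc(c1O)Oc1ccc(cc1)C[C@H]1CN(Cc3ccccc3)[C@H](CN1)C2 | intermediate
17 | (2S,5S)-N1,N4-di-Boc macrocyclic piperazine (ring A hydroxyl free) | c1cc2cc(c1O)Oc1ccc(cc1)C[C@H]1CN(C(=O)OC(C)(C)C)[C@H](CN1C(=O)OC(C)(C)C)C2 | intermediate
18 | (2S,5S)-N1,N4-di-Boc macrocyclic piperazine salicylaldehyde (formyl ortho to the ring A hydroxyl) | O=Cc1cc2cc(c1O)Oc1ccc(cc1)C[C@H]1CN(C(=O)OC(C)(C)C)[C@H](CN1C(=O)OC(C)(C)C)C2 | intermediate
19 | 2,5,6-triaminopyrimidin-4(3H)-one sulfate | Nc1nc(N)c(N)c(=O)[nH]1.OS(=O)(=O)O | starting material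
20 | Schiff base of 18 with the 5-amino group of 19 (E imine, not isolated) | Nc1nc(N)c(/N=C/c2cc3cc(c2O)Oc4ccc(cc4)C[C@H]5CN(C(=O)OC(C)(C)C)[C@H](CN5C(=O)OC(C)(C)C)C3)c(=O)[nH]1 | intermediate
21 | 8-aryl-7,8-dihydroguanine (C8 aminal, configuration at C8 not defined, not isolated) | Nc1nc2NC(c3cc4cc(c3O)Oc5ccc(cc5)C[C@H]6CN(C(=O)OC(C)(C)C)[C@H](CN6C(=O)OC(C)(C)C)C4)Nc2c(=O)[nH]1 | intermediate
22 | N1,N4-di-Boc guanipiperazine A | Nc1nc2nc(-c3cc4cc(c3O)Oc3ccc(cc3)C[C@H]3CN(C(=O)OC(C)(C)C)[C@H](CN3C(=O)OC(C)(C)C)C4)[nH]c2c(=O)[nH]1 | intermediate
23 | guanipiperazine A | Nc1nc2nc(-c3cc4cc(c3O)Oc3ccc(cc3)C[C@H]3CN[C@H](CN3)C4)[nH]c2c(=O)[nH]1 | target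

## Step count and least certain steps

Total: 15 steps. Longest linear sequence: 14 steps (3 → 23 through steps 2–15; equally 1 → 23 through steps 1 and 3–15).

**Step 9 (key step, proposed new method).**
- What may go wrong: bimolecular capture of the quinone methide, by a phenoxide carbon or an enolate of another molecule, may outrun ring closure and give oligomers.
- The stationary concentration of the C5 enolate under fluoride alone may be too low, so that the quinone methide is consumed by adventitious water.
- Fluoride or phenoxide may open the N-acyl carbamate ring.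
- The flattened diketopiperazine may hold the two arms too far apart for the strained transition state.
- Fallback (known chemistry): the ring is closed at the diaryl ether by copper-mediated intramolecular etherification on the more flexible piperazine. It sets out from 3 and returns at 17.
- N-Boc-L-tyrosine methyl ester F1 is iodinated ortho to the hydroxyl (NIS, cat. TsOH, MeCN) to N-Boc-3-iodo-L-tyrosine methyl ester F2.
- F2 is O-benzylated (BnBr, K2CO3, DMF) to N-Boc-O-benzyl-3-iodo-L-tyrosine methyl ester F3 and freed at nitrogen (HCl, dioxane) to methyl O-benzyl-3-iodo-L-tyrosinate F4.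
- EDC/HOBt coupling of F4 with 3 gives the dipeptide N-Boc-L-tyrosyl-O-benzyl-3-iodo-L-tyrosine methyl ester F5.
- TFA followed by heating the neutralised amino ester closes the diketopiperazine (2S,5S)-cyclo(tyrosyl–O-benzyl-3-iodotyrosyl) F6.
- BH3·THF reduces F6 to the (2S,5S)-2-(4-benzyloxy-3-iodobenzyl)-5-(4-hydroxybenzyl)piperazine F7, and Boc2O gives the N1,N4-di-Boc piperazine F8.
- Ullmann macro-etherification (CuI, N,N-dimethylglycine, Cs2CO3, dioxane, 100 °C, high dilution) joins the ring B phenoxide to the iodinated carbon of ring A and gives the O-benzyl ether of 17, macrocycle F9.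
- Hydrogenolysis of F9 (H2, Pd/C) gives 17.

**Step 3.**
- What may go wrong: partial racemisation at C2 by enolisation at 90 °C in the presence of carbonate; slow oxidative addition at the hindered, electron-rich iodide; competing N-arylation of the carbamate.
- Fallback: a room-temperature Chan–Lam coupling. It sets out from 2 and 5 and returns at 6.
- Miyaura borylation of 2 (B2pin2, PdCl2(dppf), KOAc, dioxane, 80 °C) gives the pinacol boronate 4-[(4-methoxybenzyl)oxy]-3-(4,4,5,5-tetramethyl-1,3,2-dioxaborolan-2-yl)benzaldehyde F10.
- Oxidative cleavage of the pinacol (NaIO4, NH4OAc, acetone/water) gives {5-formyl-2-[(4-methoxybenzyl)oxy]phenyl}boronic acid F11.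
- F11 is coupled with the phenol of 5 (Cu(OAc)2, pyridine, 4 Å MS, CH2Cl2, air, rt) to give 6.

**Step 4.**
- What may go wrong: condensation of the liberated amine with aldehyde groups of other molecules may compete with lactamisation, and the 4-methoxybenzyl cation may alkylate ring B.
- Fallback: the diketopiperazine is closed before ring A is attached, so that a free amine never meets the aldehyde. It sets out from 5 and returns at 8.
- TFA and then Et3N/MeOH convert 5 into (2S)-4-benzyl-2-(4-hydroxybenzyl)piperazine-3,6-dione F12.
- Chan–Lam coupling of F12 with boronic acid F11 (made from 2 as described for step 3; Cu(OAc)2, pyridine, CH2Cl2, air, rt) gives (2S)-4-benzyl-2-{4-[5-formyl-2-(4-methoxybenzyloxy)phenoxy]benzyl}piperazine-3,6-dione F13.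
- TFA/anisole removes the 4-methoxybenzyl group of F13 to give 8.

**Step 7.**
- What may go wrong: hydride attack at the activated C6 carbonyl with reductive ring opening, or loss of the aryl silyl ether to alkoxide.
- Fallback: the aldehyde is reduced before the imide exists, and a benzylic carbonate replaces the chloride as leaving group. It sets out from 9 and returns at 14.
- NaBH4 (MeOH/THF, 0 °C) reduces 9 to (2S)-4-benzyl-2-{4-[2-(tert-butyldimethylsilyloxy)-5-(hydroxymethyl)phenoxy]benzyl}piperazine-3,6-dione F14.
- Excess Boc2O with DMAP acylates N1 and the benzylic hydroxyl to give the N1-Boc benzylic tert-butyl carbonate F15.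
- CsF in DMF at high dilution desilylates F15, and 1,6-elimination of tert-butyl carbonate gives 13, which closes to 14 as in step 9. Steps 7 and 8 are then not needed.

**Step 14.**
- What may go wrong: air oxidation of 19 before it condenses, incomplete dehydrogenation of the aminal, oxidative degradation of the phenol, or poor mutual solubility of the partners.
- Fallback: the acylative Traube sequence. It sets out from 18 and returns at 22.
- Pinnick oxidation (NaClO2, NaH2PO4, 2-methyl-2-butene) gives the (2S,5S)-N1,N4-di-Boc macrocyclic salicylic acid F16.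
- Amide coupling of F16 with the 5-amino group of 19 (EDC, HOBt, DMF) gives the 5-aroylamino-2,6-diaminopyrimidin-4(3H)-one F17.
- Base-induced cyclodehydration of F17 (aq NaOH, EtOH, reflux) closes the imidazole ring to 22 without any oxidant.

## Further compounds

F1 | step 9 | N-Boc-L-tyrosine methyl ester | COC(=O)[C@H](Cc1ccc(O)cc1)NC(=O)OC(C)(C)C
F2 | step 9 | N-Boc-3-iodo-L-tyrosine methyl ester | COC(=O)[C@H](Cc1ccc(O)c(I)c1)NC(=O)OC(C)(C)C
F3 | step 9 | N-Boc-O-benzyl-3-iodo-L-tyrosine methyl ester | COC(=O)[C@H](Cc1ccc(OCc2ccccc2)c(I)c1)NC(=O)OC(C)(C)C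
F4 | step 9 | methyl O-benzyl-3-iodo-L-tyrosinate | COC(=O)[C@@H](N)Cc1ccc(OCc2ccccc2)c(I)c1
F5 | step 9 | N-Boc-L-tyrosyl-O-benzyl-3-iodo-L-tyrosine methyl ester | COC(=O)[C@H](Cc1ccc(OCc2ccccc2)c(I)c1)NC(=O)[C@H](Cc1ccc(O)cc1)NC(=O)OC(C)(C)C
F6 | step 9 | (2S,5S)-cyclo(tyrosyl–O-benzyl-3-iodotyrosyl) diketopiperazine | O=C1[C@H](Cc2ccc(OCc3ccccc3)c(I)c2)NC(=O)[C@H](Cc2ccc(O)cc2)N1
F7 | step 9 | (2S,5S)-2-(4-benzyloxy-3-iodobenzyl)-5-(4-hydroxybenzyl)piperazine | C1[C@H](Cc2ccc(OCc3ccccc3)c(I)c2)NC[C@H](Cc2ccc(O)cc2)N1
F8 | step 9 | di-tert-butyl (2S,5S)-2-(4-benzyloxy-3-iodobenzyl)-5-(4-hydroxybenzyl)piperazine-1,4-dicarboxylate | C1[C@H](Cc2ccc(OCc3ccccc3)c(I)c2)N(C(=O)OC(C)(C)C)C[C@H](Cc2ccc(O)cc2)N1C(=O)OC(C)(C)C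
F9 | step 9 | O-benzyl ether of 17 ((2S,5S)-N1,N4-di-Boc macrocyclic piperazine, ring A benzyloxy) | c1cc2cc(c1OCc1ccccc1)Oc1ccc(cc1)C[C@H]1CN(C(=O)OC(C)(C)C)[C@H](CN1C(=O)OC(C)(C)C)C2
F10 | step 3 | 4-[(4-methoxybenzyl)oxy]-3-(4,4,5,5-tetramethyl-1,3,2-dioxaborolan-2-yl)benzaldehyde | O=Cc1ccc(OCc2ccc(OC)cc2)c(B2OC(C)(C)C(C)(C)O2)c1
F11 | step 3 | {5-formyl-2-[(4-methoxybenzyl)oxy]phenyl}boronic acid | O=Cc1ccc(OCc2ccc(OC)cc2)c(B(O)O)c1
F12 | step 4 | (2S)-4-benzyl-2-(4-hydroxybenzyl)piperazine-3,6-dione | O=C1CN(Cc2ccccc2)C(=O)[C@H](Cc2ccc(O)cc2)N1
F13 | step 4 | (2S)-4-benzyl-2-{4-[5-formyl-2-(4-methoxybenzyloxy)phenoxy]benzyl}piperazine-3,6-dione | O=C1CN(Cc2ccccc2)C(=O)[C@H](Cc2ccc(Oc3cc(C=O)ccc3OCc3ccc(OC)cc3)cc2)N1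
F14 | step 7 | (2S)-4-benzyl-2-{4-[2-(tert-butyldimethylsilyloxy)-5-(hydroxymethyl)phenoxy]benzyl}piperazine-3,6-dione | O=C1CN(Cc2ccccc2)C(=O)[C@H](Cc2ccc(Oc3cc(CO)ccc3O[Si](C)(C)C(C)(C)C)cc2)N1
F15 | step 7 | tert-butyl (2S)-4-benzyl-2-{4-[5-(tert-butoxycarbonyloxymethyl)-2-(tert-butyldimethylsilyloxy)phenoxy]benzyl}-3,6-dioxopiperazine-1-carboxylate | O=C1CN(Cc2ccccc2)C(=O)[C@H](Cc2ccc(Oc3cc(COC(=O)OC(C)(C)C)ccc3O[Si](C)(C)C(C)(C)C)cc2)N1C(=O)OC(C)(C)C
F16 | step 14 | (2S,5S)-N1,N4-di-Boc macrocyclic piperazine salicylic acid (carboxyl ortho to the ring A hydroxyl) | OC(=O)c1cc2cc(c1O)Oc1ccc(cc1)C[C@H]1CN(C(=O)OC(C)(C)C)[C@H](CN1C(=O)OC(C)(C)C)C2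
F17 | step 14 | 5-aroylamino-2,6-diaminopyrimidin-4(3H)-one from F16 and 19 | Nc1nc(N)c(NC(=O)c2cc3cc(c2O)Oc4ccc(cc4)C[C@H]5CN(C(=O)OC(C)(C)C)[C@H](CN5C(=O)OC(C)(C)C)C3)c(=O)[nH]1
A1 | alternative 1 | bis[(E)-allylic trichloroacetimidate] of the achiral O-benzyl diaryl ether | N=C(OC/C=C/Cc1ccc(OCc2ccccc2)c(Oc2ccc(C/C=C/COC(=N)C(Cl)(Cl)Cl)cc2)c1)C(Cl)(Cl)Cl
A2 | alternative 1 | (S,S)-bis(allylic trichloroacetamide) | C=C[C@H](Cc1ccc(OCc2ccccc2)c(Oc2ccc(C[C@@H](C=C)NC(=O)C(Cl)(Cl)Cl)cc2)c1)NC(=O)C(Cl)(Cl)Cl
A3 | alternative 2 | (2S,5S)-N1,N4-di-Boc macrocyclic piperazine salicylaldehyde (same as 18) | O=Cc1cc2cc(c1O)Oc1ccc(cc1)C[C@H]1CN(C(=O)OC(C)(C)C)[C@H](CN1C(=O)OC(C)(C)C)C2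
A4 | alternative 2 | 2,5,6-triaminopyrimidin-4(3H)-one (free base of 19) | Nc1nc(N)c(N)c(=O)[nH]1
A5 | alternative 2 | N1,N4-di-Boc guanipiperazine A (same as 22) | Nc1nc2nc(-c3cc4cc(c3O)Oc3ccc(cc3)C[C@H]3CN(C(=O)OC(C)(C)C)[C@H](CN3C(=O)OC(C)(C)C)C4)[nH]c2c(=O)[nH]1
A6 | alternative 3 | N-phthaloyl-L-alanyl-O-(2-benzyloxy-5-iodophenyl)-L-tyrosine | OC(=O)[C@H](Cc1ccc(Oc2cc(I)ccc2OCc2ccccc2)cc1)NC(=O)[C@H](C)N1C(=O)c2ccccc2C1=O
A7 | alternative 3 | 14-membered cyclophane dipeptide acid | OC(=O)[C@@H]1Cc2ccc(cc2)Oc2cc(ccc2OCc2ccccc2)C[C@H](N2C(=O)c3ccccc3C2=O)C(=O)N1
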